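**Plan**
1. Numbering used: C1 is the lactone carbonyl carbon, C2–C34 are the 33 ring methylenes, and C34 is bonded to the ring oxygen. The 35-membered ring has no stereocentre, so no stereochemistry has to be introduced.
2. Retrosynthetic cuts: (a) the four contiguous methylenes C18–C21 go back to a buta-1,3-diyne C18≡C19–C20≡C21; (b) the ring is opened at C19–C20, the central bond of that diyne, giving an open-chain ester with two terminal alkynes; (c) the ester C1–O bond is cut to nonadec-18-ynoic acid and pentadec-14-yn-1-ol; (d) each chain is cut, in an internal-alkyne isomer, at the bond between the triple bond and its alkyl chain, giving but-3-yn-1-ol plus 1-bromoundecane for the C15 chain and prop-2-yn-1-ol plus 1-bromohexadecane for the C19 chain.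
3. Forward order: the C15 alkynol (two steps) and the C19 alkynoic acid (three steps) are joined by esterification; the only ring then arises by copper-mediated oxidative coupling of the two alkyne termini; hydrogenation finishes the synthesis.
4. Enabling feature: C17–C22 lie in an unbranched, unfunctionalised polymethylene arc of a ring large enough to hold six collinear atoms. C19 and C20 can therefore both be carried as acidic sp C–H termini of like polarity and united oxidatively. The alkyne oxidation level is the only helper and is removed by the final hydrogenation.

Key step: step 7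

**Route**

Step 1
Reactants: 1 but-3-yn-1-ol; 2 1-bromoundecane
Product: 5 pentadec-3-yn-1-ol, via dilithium salt 3 (not isolated), via lithium alkoxide 4 (not isolated)
Conditions: n-BuLi (2.1 equiv), THF–DMPU, −78 → 0 °C; then 2, 0 °C → rt; H2O
Reagents that add atoms: none
Why: Acetylide alkylation: double deprotonation gives the O,C-dilithio species 3, whose sp carbanion is far more nucleophilic than the aggregated alkoxide and should displace bromide from the primary halide by SN2 in the dipolar cosolvent, aqueous work-up protonating alkoxide 4.

Step 2
Reactants: 5 pentadec-3-yn-1-ol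
Product: 7 pentadec-14-yn-1-ol, via dipotassium salt 6 (not isolated)
Conditions: KH (5 equiv), H2N(CH2)3NH2, rt; then 5, 0 °C → rt; H2O, 0 °C
Reagents that add atoms: none
Why: Alkyne zipper reaction: potassium 3-aminopropylamide should walk the triple bond along the unbranched chain by successive propargyl–allenyl proton shifts away from the alkoxide end until the terminal alkyne is reached and trapped irreversibly as the acetylide in 6, which water protonates.

Step 3
Reactants: 8 prop-2-yn-1-ol; 9 1-bromohexadecane
Product: 12 nonadec-2-yn-1-ol, via dilithium salt 10 (not isolated), via lithium alkoxide 11 (not isolated)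
Conditions: n-BuLi (2.1 equiv), THF–DMPU, −78 → 0 °C; then 9, 0 → 40 °C; H2O
Reagents that add atoms: none
Why: Acetylide alkylation of the same type as step 1, the sp carbanion of the O,C-dilithio species 10 displacing bromide from the primary C16 halide by SN2, with gentle warming to keep the waxy bromide in solution.

Step 4
Reactants: 12 nonadec-2-yn-1-ol
Product: 14 nonadec-18-yn-1-ol, via dipotassium salt 13 (not isolated)
Conditions: KH (5 equiv), H2N(CH2)3NH2–THF, rt; then 12, rt; H2O, 0 °C
Reagents that add atoms: none
Why: Alkyne zipper reaction as in step 2, the migration over sixteen positions being driven to completion by irreversible formation of the terminal acetylide in 13, with THF added to keep the long-chain salts in solution.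

Step 5
Reactants: 14 nonadec-18-yn-1-ol
Product: 16 nonadec-18-ynoic acid, via aldehyde 15 (not isolated)
Conditions: CrO3, H2SO4, H2O, acetone, 0 °C → rt
Reagents that add atoms: water, O
Why: Jones oxidation: the chromate ester of the primary alcohol should collapse to aldehyde 15, whose hydrate is oxidised again to the acid, while the terminal alkyne is inert to hexavalent chromium in acidic acetone.

Step 6
Reactants: 16 nonadec-18-ynoic acid; 7 pentadec-14-yn-1-ol
Product: 18 pentadec-14-yn-1-yl nonadec-18-ynoate, via O-acylisourea 17 (not isolated)
Conditions: DCC (1.1 equiv), DMAP (0.1 equiv), CH2Cl2, 0 °C → rt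
Reagents that add atoms: none
Why: Steglich esterification: DCC should convert the acid into O-acylisourea 17, from which DMAP transfers the acyl group to the unhindered primary alcohol, neither terminal alkyne taking part.

Step 7
Reactants: 18 pentadec-14-yn-1-yl nonadec-18-ynoate
Product: 20 oxacyclopentatriaconta-19,21-diyn-2-one, via dicopper diacetylide 19 (not isolated)
Conditions: Cu(OAc)2 (10 equiv), pyridine–Et2O (4:1), 45 °C; 18 added by syringe pump over 24 h, final 2 mM
Reagents that add atoms: none
Why: Eglinton oxidative coupling: acetate/pyridine-assisted deprotonation at divalent copper converts both terminal alkynes of 18 into copper acetylides (19), and two alkynyl ligands held on a dinuclear copper unit couple reductively to form the C19–C20 sp–sp bond while two Cu(OAc)2 are reduced to CuOAc. The closest known reaction type is the classical Glaser–Eglinton macrocyclisation of α,ω-diynes, well established for macrocyclic diyne lactones and large carbocycles; it unites two carbons of the same nucleophilic polarity with no activating group beyond the alkyne C–H. The single 35-membered ring closes end to end between the two chain termini with both triple bonds endocyclic, and a ring of this size holds the six collinear atoms C17–C22 without strain. No stereocentre is formed, so no control element is needed. The selectivity required is ring closure over intermolecular coupling to linear and cyclic oligomers; it is secured by syringe-pump addition into a large excess of Cu(OAc)2, which keeps the stationary concentration of uncoupled alkyne very low, while the ester is inert to the mild pyridine medium and the two alkyne termini are the only reactive sites.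

Step 8
Reactants: 20 oxacyclopentatriaconta-19,21-diyn-2-one
Product: 21 oxacyclopentatriacontan-2-one
Conditions: H2 (1 atm), 10% Pd/C, EtOAc–THF, rt
Reagents that add atoms: none
Why: Heterogeneous catalytic hydrogenation: four equivalents of H2 should saturate the conjugated diyne on the palladium surface to the C18–C21 tetramethylene unit, and the lactone, having no benzylic or allylic C–O bond, is not hydrogenolysed.

**Compound list**

1 | but-3-yn-1-ol | C#CCCO | starting material
2 | 1-bromoundecane | CCCCCCCCCCCBr | starting material
3 | dilithium salt of but-3-yn-1-ol (O,C-dilithiated, not isolated) | [Li+].[Li+].[O-]CCC#[C-] | intermediate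
4 | lithium pentadec-3-yn-1-olate (not isolated) | CCCCCCCCCCCC#CCC[O-].[Li+] | intermediate
5 | pentadec-3-yn-1-ol | CCCCCCCCCCCC#CCCO | intermediate
6 | dipotassium salt of pentadec-14-yn-1-ol (alkoxide and terminal acetylide, not isolated) | [K+].[K+].[O-]CCCCCCCCCCCCCC#[C-] | intermediate
7 | pentadec-14-yn-1-ol | C#CCCCCCCCCCCCCCO | intermediate
8 | prop-2-yn-1-ol (propargyl alcohol) | C#CCO | starting material
9 | 1-bromohexadecane | CCCCCCCCCCCCCCCCBr | starting material
10 | dilithium salt of prop-2-yn-1-ol (O,C-dilithiated, not isolated) | [Li+].[Li+].[O-]CC#[C-] | intermediate
11 | lithium nonadec-2-yn-1-olate (not isolated) | CCCCCCCCCCCCCCCCC#CC[O-].[Li+] | intermediate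
12 | nonadec-2-yn-1-ol | CCCCCCCCCCCCCCCCC#CCO | intermediate
13 | dipotassium salt of nonadec-18-yn-1-ol (alkoxide and terminal acetylide, not isolated) | [K+].[K+].[O-]CCCCCCCCCCCCCCCCCC#[C-] | intermediate
14 | nonadec-18-yn-1-ol | C#CCCCCCCCCCCCCCCCCCO | intermediate
15 | nonadec-18-ynal (not isolated) | C#CCCCCCCCCCCCCCCCCC=O | intermediate
16 | nonadec-18-ynoic acid | C#CCCCCCCCCCCCCCCCCC(=O)O | intermediate
17 | O-(nonadec-18-ynoyl)-N,N'-dicyclohexylisourea (not isolated) | C#CCCCCCCCCCCCCCCCCC(=O)OC(=NC1CCCCC1)NC1CCCCC1 | intermediate
18 | pentadec-14-yn-1-yl nonadec-18-ynoate | C#CCCCCCCCCCCCCCCCCC(=O)OCCCCCCCCCCCCCC#C | intermediate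
19 | bis(acetatocopper) diacetylide of 18 (both alkyne termini C-bound to copper, pyridine ligands omitted, not isolated) | CC(=O)O[Cu]C#CCCCCCCCCCCCCCCCCC(=O)OCCCCCCCCCCCCCC#C[Cu]OC(C)=O | intermediate
20 | oxacyclopentatriaconta-19,21-diyn-2-one (35-membered lactone with C18≡C19–C20≡C21 in the chain numbering of the plan) | O=C1CCCCCCCCCCCCCCCCC#CC#CCCCCCCCCCCCCCO1 | intermediate
21 | oxacyclopentatriacontan-2-one (tetratriacontan-34-olide, no stereocentre) | O=C1CCCCCCCCCCCCCCCCCCCCCCCCCCCCCCCCCO1 | target

**Totals**

Total step count: 8. Longest linear sequence: 6 steps (steps 3, 4, 5, 6, 7, 8).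

**Steps most likely to fail**

Step 7. The risk is intermolecular alkyne coupling outrunning ring closure, so that linear and cyclic oligomers grow at the expense of the monomeric ring, made worse if the lipophilic substrate turns over slowly and accumulates. The fallback sets out from 7 and 16 and moves the ring closure to the ester bond. Bromination of the alkyne terminus of 7 (NBS, AgNO3 cat., acetone) should give 15-bromopentadec-14-yn-1-ol F1. Intermolecular Cadiot–Chodkiewicz coupling of F1 with 16 (CuCl cat., NH2OH·HCl, n-BuNH2, H2O–MeOH–THF, 0 °C → rt) should give 34-hydroxytetratriaconta-18,20-diynoic acid F2, so the C19–C20 bond is made between two separate molecules and needs no dilution. Hydrogenation (H2, 10% Pd/C, THF, 40 °C) should give 34-hydroxytetratriacontanoic acid F3. Yamaguchi macrolactonisation (2,4,6-trichlorobenzoyl chloride, Et3N, THF; then slow addition to DMAP in toluene at reflux) then closes the ring at the C1–O bond and comes back to the route at target 21.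

Step 4. The risk is the triple-bond migration stalling part-way along its sixteen positions because the long-chain alkoxide salts aggregate or precipitate, leaving internal alkyne isomers that cannot be separated. The fallback sets out from 7, whose shorter migration is less demanding, and builds the chain by extension instead of isomerisation. Appel bromination (CBr4, PPh3, CH2Cl2, 0 °C) should give 15-bromopentadec-1-yne F4. Copper-catalysed sp3–sp3 coupling with [4-(oxan-2-yloxy)butyl]magnesium chloride (2.5 equiv, the first equivalent being consumed by the acetylenic C–H, which is restored on work-up; Li2CuCl4 cat., THF, −10 °C → rt) should give 2-(nonadec-18-yn-1-yloxy)oxane F5, racemic at the acetal carbon. Acetal cleavage (PPTS, MeOH, 50 °C) comes back to the route at 14.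

Step 3. The risk is slow C-alkylation by the waxy C16 bromide with the sparingly soluble dilithio salt, which lets O-alkylation and elimination of the bromide compete. The fallback sets out from 8 and masks the hydroxyl so that only one anionic site remains. Acetalisation (3,4-dihydro-2H-pyran, PPTS cat., CH2Cl2) should give 2-(prop-2-yn-1-yloxy)oxane F6, racemic at the acetal carbon. Monolithiation and alkylation with 9 (n-BuLi 1.05 equiv, THF–DMPU, −78 °C → rt) should give 2-(nonadec-2-yn-1-yloxy)oxane F7, racemic at the acetal carbon. Acetal cleavage (PPTS, MeOH, 50 °C) comes back to the route at 12.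

**Further compounds**

F1 | step 7 | 15-bromopentadec-14-yn-1-ol | OCCCCCCCCCCCCCC#CBr
F2 | step 7 | 34-hydroxytetratriaconta-18,20-diynoic acid | OCCCCCCCCCCCCCC#CC#CCCCCCCCCCCCCCCCCC(=O)O
F3 | step 7 | 34-hydroxytetratriacontanoic acid | OC(=O)CCCCCCCCCCCCCCCCCCCCCCCCCCCCCCCCCO
F4 | step 4 | 15-bromopentadec-1-yne | C#CCCCCCCCCCCCCCBr
F5 | step 4 | 2-(nonadec-18-yn-1-yloxy)oxane (racemic) | C#CCCCCCCCCCCCCCCCCCOC1CCCCO1
F6 | step 3 | 2-(prop-2-yn-1-yloxy)oxane (racemic) | C#CCOC1CCCCO1
F7 | step 3 | 2-(nonadec-2-yn-1-yloxy)oxane (racemic) | CCCCCCCCCCCCCCCCC#CCOC1CCCCO1
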